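**The fork.** If I follow one molecule of starting material, it ends either as product or off the product path, so the oak question is a partition ratio (a selectivity factor): share not made against share made.

| setting | alder | elm | cedar | maple | oak |
|---|---|---|---|---|---|
| starting material | 0.300 M | 0.150 M | 0.900 M | 0.300 M | 0.900 M |
| reagent | 0.450 M | 0.300 M | 0.450 M | 1.40 M | 1.40 M |
| time |  |  |  |  | 100 min |

- alder run (time / min: [product] / M): 4.4: 0.0391; 13: 0.0832; 26: 0.1210; 41: 0.1435; 58: 0.1546; 78: 0.1634; 100: 0.1674
- elm run (time / min: [product] / M): 4.4: 0.0089; 13: 0.0237; 26: 0.0386; 41: 0.0494; 58: 0.0575; 78: 0.0650; 100: 0.0696
- cedar run (time / min: [product] / M): 4.4: 0.0947; 13: 0.1747; 26: 0.2280; 41: 0.2521; 58: 0.2673; 78: 0.2765; 100: 0.2837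
- maple run (time / min: [product] / M): 4.4: 0.2194; 13: 0.2696; 26: 0.2755; 41: 0.2744; 58: 0.2732; 78: 0.2745; 100: 0.2756

(readings scatter by 9 × 10⁻⁴ M)

* the exponent of [reagent] in the starting rate at the charge of the alder run (at the point where two percent of the starting material have become product)
* the exponent of [starting material] in the starting rate at the charge of the alder run (at the point where two percent of the starting material have become product) (one fixed amount of product, the same in the runs compared)
* product in the oak run at 100 min, as a share of the starting material charged

- Overall: starting material + reagent -> product.
- Constant volume, constant temperature.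
- An order is taken over about fifteen percent of the charge, up and down.

**What matters.** The time 100 min matters little if oak behaves like maple, whose reagent charge it shares: maple reads 0.2755 M at 26 min and 0.2756 M at 100 min. The reagent spent and maple's last reading are the inputs I size below, once the constant stands.

**The constant.** The share at 100 min falls from 55.8 % in alder to 31.5 % in cedar, at equal reagent, and rises to 91.9 % in maple, at alder's starting material. I assume the partition ratio follows starting material over reagent squared, both taken at the midpoint, the mean of first and last values, with the starting material counted as used up at the end and one reagent spent per product. Maple then gives the fork constant, the partition ratio times midpoint reagent squared over midpoint starting material: 0.940 M.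

**My reckoning.** For oak, with a trial share of 0.7 setting the reagent spent, the partition ratio is 0.359, so the share I commit to is 73.6 %. Holding reagent at its charge instead gives 82.2 %. One scatter on maple's last reading shifts my share by 0.71 percentage points.

**The forecast.** It says “Starting material is therefore being lost to a side path.” It gives orders 2 (1.8 to 2.2) in reagent and 1 (0.8 to 1.2) in starting material, and 74 % (67 % to 81 %) for oak.

**The result.** Oak gives 78.6 %, with orders 2.1 and 1.0.

    starting material + 2 reagent → product + reagent (0.1764 L² mol⁻² min⁻¹)
    starting material + reagent + product → 2 product (0.3702 L² mol⁻² min⁻¹)
    2 starting material → homo dimer (0.1092 L mol⁻¹ min⁻¹)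

Removing the homo dimer step moves the readings by 98 times the scatter. Oak's partition ratio is 0.272, lower than the reckoned 0.359. The fork constant gives alder 48.8 %, less than its 55.8 % at 100 min.

(The runs stem from a simulated flask with made-up constants, and the scatter is random.)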